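**Plan**

- Retrosynthesis: the three O-benzyl groups and the acetyl group come off first. The quinone ring is then cut at two ring bonds, C(=O)–C(OAc) and C(=O)–C(aryl), giving a four-carbon unit O=C–C(O)=C(Ar)–C=O and a two-carbon unit C(O)=C(Ar).
- Enabling feature: the four-carbon unit is an ene-1,4-dione, i.e. a cyclobutene-1,2-dione (from squaric acid) opened between its two carbonyl carbons by cobalt. The two-carbon unit, an sp2 C=C with one oxygen and one aryl inside a quinone, is a siloxyalkyne at the correct oxidation level. Each half brings one aryl group and one ring oxygen, masked differently (benzyl against silyl), so the single acetate is placed without selection among hydroxyl groups.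
- Forward order: squaric acid → dibenzyl squarate → 3-aryl-4-benzyloxycyclobutenedione → maleoylcobalt complex; arylacetylene → siloxyalkyne. One annulation joins the halves and forms the quinone ring (the only ring made). The silyl group is lost on work-up, the free enol is acetylated, and the benzyl groups are removed last.
- Symmetry used at the end: the ring carries oxygen on four carbons (1,2,4,5) and identical aryl groups on the other two, so any monoacetate on a ring oxygen is the same compound after reoxidation.
- Stereochemistry: the target is achiral, with no stereocentre and no stereogenic double bond; nothing has to be controlled.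

Key step: step 5

Remark: the orientation of the alkyne in step 5 is argued from mechanism, not from a direct precedent with a siloxyalkyne; it is the main uncertainty of the route.

**Step 1**
Reactants: 1 squaric acid (3,4-dihydroxycyclobut-3-ene-1,2-dione)
Product: 2 dibenzyl squarate (3,4-bis(benzyloxy)cyclobut-3-ene-1,2-dione)
Conditions: BnOH (4 equiv), toluene, reflux, Dean–Stark trap
Reagents that add atoms: benzyl alcohol, OCc1ccccc1
Why: Esterification of the vinylogous diacid with azeotropic removal of water, the standard preparation of dialkyl squarates, should give the diester.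

**Step 2**
Reactants: 3 1-(benzyloxy)-4-bromobenzene; 2 dibenzyl squarate
Product: 6 3-(benzyloxy)-4-[4-(benzyloxy)phenyl]cyclobut-3-ene-1,2-dione, via aryllithium 4 (not isolated), via carbinol adduct 5 (not isolated)
Conditions: n-BuLi, THF, −78 °C; add 2, −78 °C; then 12 M HCl, CH2Cl2, rt
Reagents that add atoms: water, O
Why: Bromine–lithium exchange, 1,2-addition of the aryllithium to one carbonyl of the squarate and acid-induced 1,3-carbonyl transposition (loss of water, addition of water at the vinylogous position, loss of benzyl alcohol from the hemiketal) form the established route from squarates to 3-alkoxy-4-arylcyclobutenediones.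

**Step 3**
Reactants: 7 1-(benzyloxy)-4-ethynylbenzene
Product: 10 ({[4-(benzyloxy)phenyl]ethynyl}oxy)tri(propan-2-yl)silane, via lithium acetylide 8 (not isolated), via lithium ynolate 9 (not isolated)
Conditions: LiN(SiMe3)2, THF, −78 °C; t-BuOOLi (from t-BuOOH and LiN(SiMe3)2), −78 → 0 °C; TIPSOTf, −78 °C → rt
Reagents that add atoms: tert-butyl hydroperoxide, CC(C)(C)OO; triisopropylsilyl trifluoromethanesulfonate, CC(C)[Si](C(C)C)(C(C)C)OS(=O)(=O)C(F)(F)F
Why: Oxygen transfer from lithium tert-butyl peroxide to the lithium acetylide should give the ynolate (acetylide oxidation), which the bulky silyl triflate should silylate on oxygen to give the siloxyalkyne, the usual preparation of this class.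

**Step 4**
Reactants: 6 3-(benzyloxy)-4-[4-(benzyloxy)phenyl]cyclobut-3-ene-1,2-dione
Product: 12 chloro(dimethylglyoxime)(pyridine) maleoylcobalt complex (five-membered cobaltacyclopentene-2,5-dione carrying 3-benzyloxy and 4-[4-(benzyloxy)phenyl]; trivalent cobalt with chloride, pyridine and N,N-bound neutral dimethylglyoxime), via bis(triphenylphosphine) complex 11 (not isolated)
Conditions: ClCo(PPh3)3 (1.1 equiv), benzene, rt; then dimethylglyoxime, pyridine, rt
Reagents that add atoms: chlorotris(triphenylphosphine)cobalt, Cl[Co-3]([P+](c1ccccc1)(c1ccccc1)c1ccccc1)([P+](c1ccccc1)(c1ccccc1)c1ccccc1)[P+](c1ccccc1)(c1ccccc1)c1ccccc1; dimethylglyoxime, CC(=NO)C(C)=NO; pyridine, c1ccncc1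
Why: Oxidative addition of monovalent cobalt into the bond between the two carbonyl carbons of the cyclobutenedione should give the maleoyl metallacycle of trivalent cobalt, and exchange of the phosphines for dimethylglyoxime and pyridine should give the octahedral, air-stable complex used for quinone synthesis (C–C bond insertion, then ligand exchange).

**Step 5**
Reactants: 12 maleoylcobalt dimethylglyoxime complex; 10 ({[4-(benzyloxy)phenyl]ethynyl}oxy)tri(propan-2-yl)silane
Product: 14 2-(benzyloxy)-3,6-bis[4-(benzyloxy)phenyl]-5-hydroxycyclohexa-2,5-diene-1,4-dione, via siloxyquinone 13 (not isolated)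
Conditions: SnCl4 (1.0 equiv, premixed with 12), ClCH2CH2Cl, −20 °C → rt, slow addition of 10; then 1 M HCl, THF, rt
Reagents that add atoms: none
Why: The Lewis acid opens a coordination site and the alkyne binds; the acyl carbon attached to the benzyloxy-bearing ring carbon migrates to the aryl-bearing (β) carbon of the siloxyalkyne, giving a seven-membered cobaltacycle whose vinyl–cobalt carbon carries the silyloxy group, and C–C reductive elimination with the second acyl carbon releases the quinone and low-valent cobalt. The closest known reaction type is the benzoquinone synthesis from maleoylcobalt dimethylglyoxime complexes and alkynes under SnCl4 promotion, established for alkoxy-substituted maleoyl complexes and unsymmetrical alkynes. The six-membered quinone ring is closed in a formal [4+2] metal-mediated annulation, the last bond by reductive elimination from the seven-membered metallacycle, and no stereocentre is formed. The step needs one orientation of the alkyne: aryl-bearing carbon to the acyl next to C–OBn and oxygen-bearing carbon to the acyl next to the aryl-bearing carbon, which gives the 2,5-dioxy-3,6-diaryl pattern and not the 2,3-dioxy isomer. This should be secured by SnCl4 binding the more basic oxygen, that of the vinylogous-ester acyl group (conjugated with OBn through the ring C=C), which leaves the other cobalt–acyl bond to insert, and by the usual sense of carbometalation of ynol ethers (carbon to the β-carbon, metal to the oxygen-bearing carbon). The bulky Si(iPr)3 group and premixing of the complex with SnCl4 should protect the siloxyalkyne from acid-induced decomposition, and the silyl vinylogous ester should be cleaved by the acidic work-up.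

**Step 6**
Reactants: 14 2-(benzyloxy)-3,6-bis[4-(benzyloxy)phenyl]-5-hydroxycyclohexa-2,5-diene-1,4-dione
Product: 15 4-(benzyloxy)-2,5-bis[4-(benzyloxy)phenyl]-3,6-dioxocyclohexa-1,4-dien-1-yl acetate
Conditions: Ac2O (1.5 equiv), pyridine, CH2Cl2, 0 °C → rt
Reagents that add atoms: acetic anhydride, CC(=O)OC(C)=O
Why: O-Acylation of the acidic 2-hydroxyquinone (a vinylogous carboxylic acid) is the standard preparation of acetoxyquinones, and it should be unambiguous here because this is the only free hydroxyl group and either oxygen of the ambident anion leads to the same para-quinone acetate.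

**Step 7**
Reactants: 15 4-(benzyloxy)-2,5-bis[4-(benzyloxy)phenyl]-3,6-dioxocyclohexa-1,4-dien-1-yl acetate
Product: 17 4-hydroxy-2,5-bis(4-hydroxyphenyl)-3,6-dioxocyclohexa-1,4-dien-1-yl acetate, via leuco acetate 16 (not isolated)
Conditions: H2 (1 atm), 10% Pd/C, EtOAc, rt; filter under Ar; then air, EtOAc, rt
Reagents that add atoms: none
Why: Neutral hydrogenolysis should cleave the three benzyl ethers while reducing the quinone to a hydroquinone whose aryl acetate is stable, and autoxidation in air should restore the quinone (hydrogenolysis, then hydroquinone autoxidation); an acetyl shift between neighbouring ring oxygens in the leuco form would give the same product because of the ring symmetry.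

**Compound list**

1 | squaric acid (3,4-dihydroxycyclobut-3-ene-1,2-dione) | O=C1C(O)=C(O)C1=O | starting material
2 | dibenzyl squarate (3,4-bis(benzyloxy)cyclobut-3-ene-1,2-dione) | O=C1C(OCc2ccccc2)=C(OCc2ccccc2)C1=O | intermediate
3 | 1-(benzyloxy)-4-bromobenzene | Brc1ccc(OCc2ccccc2)cc1 | starting material
4 | [4-(benzyloxy)phenyl]lithium | [Li]c1ccc(OCc2ccccc2)cc1 | intermediate
5 | 2,3-bis(benzyloxy)-4-[4-(benzyloxy)phenyl]-4-hydroxycyclobut-2-en-1-one (racemic) | O=C1C(OCc2ccccc2)=C(OCc2ccccc2)C1(O)c1ccc(OCc2ccccc2)cc1 | intermediate
6 | 3-(benzyloxy)-4-[4-(benzyloxy)phenyl]cyclobut-3-ene-1,2-dione | O=C1C(=O)C(c2ccc(OCc3ccccc3)cc2)=C1OCc1ccccc1 | intermediate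
7 | 1-(benzyloxy)-4-ethynylbenzene | C#Cc1ccc(OCc2ccccc2)cc1 | starting material
8 | lithium [4-(benzyloxy)phenyl]acetylide | [Li]C#Cc1ccc(OCc2ccccc2)cc1 | intermediate
9 | lithium 2-[4-(benzyloxy)phenyl]ethyn-1-olate | [Li]OC#Cc1ccc(OCc2ccccc2)cc1 | intermediate
10 | ({[4-(benzyloxy)phenyl]ethynyl}oxy)tri(propan-2-yl)silane | CC(C)[Si](C(C)C)(C(C)C)OC#Cc1ccc(OCc2ccccc2)cc1 | intermediate
11 | chlorobis(triphenylphosphine) maleoylcobalt complex (cobaltacyclopentene-2,5-dione with 3-benzyloxy and 4-[4-(benzyloxy)phenyl]) | Cl[Co-2]1([P+](c2ccccc2)(c2ccccc2)c2ccccc2)([P+](c2ccccc2)(c2ccccc2)c2ccccc2)C(=O)C(OCc2ccccc2)=C(c2ccc(OCc3ccccc3)cc2)C1=O | intermediate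
12 | chloro(dimethylglyoxime)(pyridine) maleoylcobalt complex (same cobaltacycle) | Cl[Co-3]12([n+]3ccccc3)(C(=O)C(OCc3ccccc3)=C(c3ccc(OCc4ccccc4)cc3)C1=O)[N+](O)=C(C)C(C)=[N+]2O | intermediate
13 | 2-(benzyloxy)-3,6-bis[4-(benzyloxy)phenyl]-5-{[tri(propan-2-yl)silyl]oxy}cyclohexa-2,5-diene-1,4-dione | CC(C)[Si](C(C)C)(C(C)C)OC1=C(c2ccc(OCc3ccccc3)cc2)C(=O)C(OCc2ccccc2)=C(c2ccc(OCc3ccccc3)cc2)C1=O | intermediate
14 | 2-(benzyloxy)-3,6-bis[4-(benzyloxy)phenyl]-5-hydroxycyclohexa-2,5-diene-1,4-dione | OC1=C(c2ccc(OCc3ccccc3)cc2)C(=O)C(OCc2ccccc2)=C(c2ccc(OCc3ccccc3)cc2)C1=O | intermediate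
15 | 4-(benzyloxy)-2,5-bis[4-(benzyloxy)phenyl]-3,6-dioxocyclohexa-1,4-dien-1-yl acetate | CC(=O)OC1=C(c2ccc(OCc3ccccc3)cc2)C(=O)C(OCc2ccccc2)=C(c2ccc(OCc3ccccc3)cc2)C1=O | intermediate
16 | 2,4,5-trihydroxy-3,6-bis(4-hydroxyphenyl)phenyl acetate | CC(=O)Oc1c(-c2ccc(O)cc2)c(O)c(O)c(-c2ccc(O)cc2)c1O | intermediate
17 | 4-hydroxy-2,5-bis(4-hydroxyphenyl)-3,6-dioxocyclohexa-1,4-dien-1-yl acetate | CC(=O)OC1=C(c2ccc(O)cc2)C(=O)C(O)=C(c2ccc(O)cc2)C1=O | target

**Summary**

Total step count: 7. Longest linear sequence: 6 steps (1, 2, 4, 5, 6, 7); step 3 is a one-step branch.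

Steps most likely to fail:

Step 5. The alkyne may insert in the reverse orientation and lead to the 2,3-dioxy-5,6-diaryl quinone, or the siloxyalkyne may be consumed by the Lewis acid before it reaches cobalt. The fallback gives up the annulation and builds the terphenylquinone by a twofold Suzuki coupling.
- It sets out from aryllithium 4 (made from 3 as in step 2), which with B(OMe)3 at −78 °C and acidic work-up should give 4-(benzyloxy)phenylboronic acid F1.
- Bromanil with NaOMe in methanol should give 2,5-dibromo-3,6-dimethoxycyclohexa-2,5-diene-1,4-dione F2.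
- Coupling of F2 with two equivalents of F1 (Pd(PPh3)4, K2CO3, dioxane–water, 80 °C) should give 2,5-bis[4-(benzyloxy)phenyl]-3,6-dimethoxycyclohexa-2,5-diene-1,4-dione F3.
- Hydrolysis of both vinylogous methyl esters (NaOH, aqueous methanol–dioxane, then HCl) should give 2,5-bis[4-(benzyloxy)phenyl]-3,6-dihydroxycyclohexa-2,5-diene-1,4-dione F4.
- One equivalent of Ac2O in pyridine should give, beside recoverable F4 and diacetate, 2,5-bis[4-(benzyloxy)phenyl]-4-hydroxy-3,6-dioxocyclohexa-1,4-dien-1-yl acetate F5; the two enolic hydroxyl groups of F4 are equivalent, so only one monoacetate can form.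
- Hydrogenolysis of F5 under the conditions of step 7 should give leuco acetate 16, where the fallback comes back to the route.

Step 7. The acetyl group may be lost by transfer or hydrolysis during reduction and aerobic reoxidation, or the hindered vinylogous benzyl ester may be cleaved incompletely. The fallback replaces the redox sequence by a non-reductive Lewis-acid debenzylation. It sets out from 15: BCl3 with pentamethylbenzene as cation scavenger in CH2Cl2 at −78 °C should cleave the two aryl benzyl ethers and the vinylogous benzyl ester and leave the acetate. It comes back to the route at 17 without passing through the leuco form, and makes no new compound (F0).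

Step 3. Oxygen transfer to the acetylide may be incomplete, or the ynolate may be attacked further by the peroxide, so that little siloxyalkyne survives isolation. The fallback reaches the same ynolate by ester homologation (Kowalski ester homologation).
- It sets out from aryllithium 4, which with ethyl chloroformate (inverse addition, −78 °C) should give ethyl 4-(benzyloxy)benzoate F6.
- Addition of dibromomethyllithium (CH2Br2, lithium 2,2,6,6-tetramethylpiperidide, THF, −78 °C) and collapse of the adduct should give 1-[4-(benzyloxy)phenyl]-2,2-dibromoethan-1-one F7, held as its lithium enolate.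
- Bromine–lithium exchange with n-BuLi and warming should trigger the 1,2-aryl shift to lithium ynolate 9, where the fallback comes back to the route before silylation to 10.

**Further compounds**

F1 | step 5 | 4-(benzyloxy)phenylboronic acid | OB(O)c1ccc(OCc2ccccc2)cc1
F2 | step 5 | 2,5-dibromo-3,6-dimethoxycyclohexa-2,5-diene-1,4-dione | COC1=C(Br)C(=O)C(OC)=C(Br)C1=O
F3 | step 5 | 2,5-bis[4-(benzyloxy)phenyl]-3,6-dimethoxycyclohexa-2,5-diene-1,4-dione | COC1=C(c2ccc(OCc3ccccc3)cc2)C(=O)C(OC)=C(c2ccc(OCc3ccccc3)cc2)C1=O
F4 | step 5 | 2,5-bis[4-(benzyloxy)phenyl]-3,6-dihydroxycyclohexa-2,5-diene-1,4-dione | OC1=C(c2ccc(OCc3ccccc3)cc2)C(=O)C(O)=C(c2ccc(OCc3ccccc3)cc2)C1=O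
F5 | step 5 | 2,5-bis[4-(benzyloxy)phenyl]-4-hydroxy-3,6-dioxocyclohexa-1,4-dien-1-yl acetate | CC(=O)OC1=C(c2ccc(OCc3ccccc3)cc2)C(=O)C(O)=C(c2ccc(OCc3ccccc3)cc2)C1=O
F0 | step 7 | none | none
F6 | step 3 | ethyl 4-(benzyloxy)benzoate | CCOC(=O)c1ccc(OCc2ccccc2)cc1
F7 | step 3 | 1-[4-(benzyloxy)phenyl]-2,2-dibromoethan-1-one | BrC(Br)C(=O)c1ccc(OCc2ccccc2)cc1
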